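The numbers in the tables are calculated for an exercise.

Amounts first, since you want a quick number: at 30.0 min the south-east run, which is this same flask followed so far, holds 18.0% substrate, 29.9% isomer of the product and 0.9% target.

| setting | south-east | flask |
|---|---|---|
| substrate | 1.5 M | 1.5 M |
| partner | 0.90 M | 0.900 M |
| remark | the very flask that is asked about, followed so far |  |
| time |  | 2.5 h |

- south-east (time / min: isomer of the product / %, target / %, substrate / %): 8.00: 15.0, 11.2, 48.9; 15.0: 23.0, 4.4, 34.7; 25.0: 28.6, 3.4, 21.1; 30.0: 29.9, 0.9, 18.0

(scatter of a reading: 1 percentage point)

- the earlier runs were read with a standard deviation of 1 percentage point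
- steps that have been proposed: substrate + partner <-> target; target -> over-reaction product; substrate + partner <-> isomer of the product; substrate <-> dormant form

- ratio of isomer of the product to target at 3.0 s
- ratio of isomer of the product to target at 2.5 min
- ratio of isomer of the product to target at 2.5 h
- which of isomer of the product and target there is more of at 2.5 h

1. Take the isomer share (a selectivity): the isomer of the product standing in the south-east run, divided by the substrate lost so far. Replace its curve by the mean of the last 3 readings, which gives 36.0%.

2. Check the error of that mean: the share moves by 1.2 percentage points between 15.0 min and 30.0 min, with readings scattered by 1 point. So a flat share will do.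

3. My own reckoning: if the flask loses its whole substrate charge, it ends near 36.0% isomer of the product. Target is read less finely: its last reading is 0.9%, with a scatter of 1 point. The ratio read at 30.0 min is 33.2, so I commit to the isomer of the product leading at 2.5 h and leave the size of the ratio open.

4. Your forecast gives 0.9, 1.1 and 300 for the three ratios, with isomer of the product in the lead: “Target is drained while the isomer persists”.

5. The flask gives 0.347, 0.598 and 243, with isomer of the product in the lead, 34.1% against 0.140% target.

    substrate + partner ⇌ target (K = 0.580 M⁻¹, k = 0.00320 M⁻¹ s⁻¹)
    target → over-reaction product (k = 0.00140 s⁻¹)
    substrate + partner ⇌ isomer of the product (K = 260 M⁻¹, k = 0.00110 M⁻¹ s⁻¹)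
    substrate ⇌ dormant form (K = 9.00, k = 5.30 × 10⁻⁴ s⁻¹)

In this flask the isomer of the product has a half-life of 46 h for going back, longer than the 2.5 h asked about, while substrate + partner and target relax with a half-life of 1.94 min, shorter than that time. At 2.5 h the isomer share gives 34.6% in this flask, which holds 34.1%. In the neighbour flask with 0.38 M substrate the share gives 35.6%, less than the 48.1% it holds, and its dormant form stands at 21.5% against 41.2% here.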